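**Plan**
- Retrosynthesis first removes the five benzyl ethers and cuts the C6 styryl C=C (phosphonate olefination), then the O1–C2 bond of the dihydrofuran, then three bonds of ring A at once (C3a–C4, C7–C7a, C4–C5), leaving a silyl ynol ether and a cyclobutenone.
- The feature that allows this: ring A is a 2-substituted resorcinol. O1 (on C7a) and the C4 hydroxyl are meta, C3a lies between them, and the styryl carbon C6 is para to C3a; this is the pattern a vinylketene/ynol ether benzannulation delivers.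
- Forward order: an Evans aldol joins the two aryl-bearing chain carbons, the acyl carbon is turned into a triisopropylsilyl ynol ether, ring A is built onto it, the dihydrofuran ring closes, and the stilbene arm is attached last.
- Stereochemistry: C3 is the α-carbon of the (R)-4-benzyloxazolidinone aldol; C2 is set trans to C3 when the p-benzyloxybenzyl cation is trapped by the phenol; the alkene is E from the Horner–Wadsworth–Emmons step.

Key step: step 10

Remark: acid 1 is assumed to be a catalogue compound; the carbinol centre made in step 2 is re-formed in step 12, so only the α-centre of the aldol has to be controlled.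

**Step 1**
Reactants: 1 3,5-bis(benzyloxy)phenylacetic acid; 2 (4R)-4-benzyl-1,3-oxazolidin-2-one
Product: 4 (4R)-4-benzyl-3-{[3,5-bis(benzyloxy)phenyl]acetyl}-1,3-oxazolidin-2-one, via mixed pivalic anhydride 3 (not isolated)
Conditions: PivCl, Et3N, THF, −20 °C; then 2, LiCl, −20 °C → rt
Reagents that add atoms: none
Why: Mixed-anhydride N-acylation of an oxazolidinone (attachment of the Evans auxiliary), in which LiCl/Et3N activates the carbamate nitrogen to take the arylacetyl group from the less hindered carbonyl of 3; no stereocentre is formed.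

**Step 2**
Reactants: 4 (4R)-4-benzyl-3-{[3,5-bis(benzyloxy)phenyl]acetyl}-1,3-oxazolidin-2-one; 5 3,4-bis(benzyloxy)benzaldehyde
Product: 7 (4R)-4-benzyl-3-{(2R,3R)-3-[3,4-bis(benzyloxy)phenyl]-2-[3,5-bis(benzyloxy)phenyl]-3-hydroxypropanoyl}-1,3-oxazolidin-2-one, via dibutylboron Z-enolate 6 (not isolated)
Conditions: Bu2BOTf, i-Pr2NEt, CH2Cl2, 0 °C; 5, −78 → 0 °C; then pH 7 buffer, MeOH, H2O2
Reagents that add atoms: none
Why: Evans syn-aldol reaction, in which the Z-boron enolate reacts through a closed Zimmerman–Traxler transition state on the face away from the benzyl group of the (R)-auxiliary, setting the aryl-bearing α-carbon (future C3) as R with the carbinol syn to it.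

**Step 3**
Reactants: 7 syn-aldol adduct
Product: 8 (4R)-4-benzyl-3-{(2R,3R)-3-[3,4-bis(benzyloxy)phenyl]-2-[3,5-bis(benzyloxy)phenyl]-3-(tert-butyldimethylsilyloxy)propanoyl}-1,3-oxazolidin-2-one
Conditions: TBSOTf, 2,6-lutidine, CH2Cl2, 0 °C
Reagents that add atoms: tert-butyldimethylsilyl triflate, CC(C)(C)[Si](C)(C)OS(=O)(=O)C(F)(F)F
Why: Silylation of a hindered secondary aldol hydroxyl with a silyl triflate and a non-nucleophilic base is routine; it blocks retro-aldol cleavage and protects the oxygen for the organolithium chemistry ahead.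

**Step 4**
Reactants: 8 silylated imide
Product: 9 (2S,3R)-3-[3,4-bis(benzyloxy)phenyl]-2-[3,5-bis(benzyloxy)phenyl]-3-(tert-butyldimethylsilyloxy)propan-1-ol
Conditions: LiBH4, MeOH, THF, 0 °C
Reagents that add atoms: none
Why: Reductive removal of the Evans auxiliary with LiBH4 attacks the exocyclic imide carbonyl and leaves the silyl and benzyl ethers and the α-aryl centre untouched (the descriptor changes only through the priority rules).

**Step 5**
Reactants: 9 primary alcohol
Product: 10 (2R,3R)-3-[3,4-bis(benzyloxy)phenyl]-2-[3,5-bis(benzyloxy)phenyl]-3-(tert-butyldimethylsilyloxy)propanal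
Conditions: Dess–Martin periodinane, CH2Cl2, 0 °C → rt; used crude
Reagents that add atoms: none
Why: Dess–Martin oxidation is base-free, which the easily enolised α-aryl aldehyde requires, and the aldehyde is carried on at once.

**Step 6**
Reactants: 10 α-aryl aldehyde
Product: 11 (3R,4R)-4-[3,4-bis(benzyloxy)phenyl]-3-[3,5-bis(benzyloxy)phenyl]-1,1-dibromo-4-(tert-butyldimethylsilyloxy)but-1-ene
Conditions: CBr4, PPh3, Zn, CH2Cl2, rt; then 10, 0 °C → rt
Reagents that add atoms: carbon tetrabromide, BrC(Br)(Br)Br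
Why: Ramirez dibromo-olefination (first stage of the Corey–Fuchs sequence) with the preformed, non-basic ylide converts the aldehyde without exposing its α-aryl centre to base.

**Step 7**
Reactants: 11 dibromoalkene
Product: 14 (3S,4R)-4-[3,4-bis(benzyloxy)phenyl]-3-[3,5-bis(benzyloxy)phenyl]-4-(tert-butyldimethylsilyloxy)-1-(triisopropylsilyloxy)but-1-yne, via lithium acetylide 12 (not isolated), via lithium ynolate 13 (not isolated)
Conditions: n-BuLi (2.1 equiv), THF, −78 °C; LiOOt-Bu [from t-BuOOH, LiN(SiMe3)2], −78 → 0 °C; TIPSOTf, −78 °C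
Reagents that add atoms: tert-butyl hydroperoxide, CC(C)(C)OO; triisopropylsilyl triflate, CC(C)[Si](OS(=O)(=O)C(F)(F)F)(C(C)C)C(C)C
Why: Corey–Fuchs rearrangement (Br/Li exchange, 1,2-hydride shift) gives the acetylide, which lithium tert-butyl peroxide oxidises at carbon to the ynolate (Julia oxidation of acetylides) and the bulky silyl triflate traps on oxygen; the anionic alkyne terminus disfavours removal of the C3–H.

**Step 8**
Reactants: 15 tert-butyldimethyl(prop-2-yn-1-yloxy)silane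
Product: 16 3-[(tert-butyldimethylsilyloxy)methyl]-4,4-dichlorocyclobut-2-en-1-one
Conditions: Cl3CCOCl, Zn–Cu couple, Et2O/DME, rt
Reagents that add atoms: trichloroacetyl chloride, ClC(Cl)(Cl)C(Cl)=O
Why: Dichloroketene, generated in the flask by zinc dechlorination, adds to the terminal alkyne in a [2+2] cycloaddition with the terminal carbon bonding to the ketene carbonyl carbon, which places the substituent on C3.

**Step 9**
Reactants: 16 dichlorocyclobutenone
Product: 17 3-[(tert-butyldimethylsilyloxy)methyl]cyclobut-2-en-1-one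
Conditions: Zn, AcOH, TMEDA, EtOH, 0 °C
Reagents that add atoms: none
Why: Reductive dechlorination of the α,α-dichloroketone with zinc in buffered acetic acid is the standard route to 3-substituted cyclobutenones and is mild enough for the silyl ether and the strained enone.

**Step 10**
Reactants: 14 triisopropylsilyl ynol ether; 17 3-[(tert-butyldimethylsilyloxy)methyl]cyclobut-2-en-1-one
Product: 21 2-{(1S,2R)-2-[3,4-bis(benzyloxy)phenyl]-1-[3,5-bis(benzyloxy)phenyl]-2-(tert-butyldimethylsilyloxy)ethyl}-5-[(tert-butyldimethylsilyloxy)methyl]-3-(triisopropylsilyloxy)phenol, via vinylketene 18 (not isolated), via 4-vinylcyclobutenone 19 (not isolated), via dienylketene 20 (not isolated)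
Conditions: PhMe, 80 °C, then 110 °C (17 in slight excess)
Reagents that add atoms: none
Why: Heating opens 17 by a 4π electrocyclic ring opening to vinylketene 18, whose carbonyl carbon bonds to the nucleophilic, chain-bearing carbon of the ynol ether in a regiospecific [2+2] cycloaddition giving 19; a second 4π opening gives dienylketene 20, which closes and tautomerises to the phenol. This is the Danheiser benzannulation of a cyclobutenone with a triisopropylsilyl ynol ether, the established way to resorcinol monosilyl ethers. Ring A closes by 6π electrocyclization, which makes C4–C5 after the [2+2] step has made C3a–C4 and C7–C7a (ring A is symmetric about the C3a–C6 axis, so the two oxygen-bearing carbons are interchangeable). No stereocentre is formed, and the C3 centre from step 2 is a spectator because the conditions are neutral and free of base or metal. The selectivity needed is regiochemical, with the chain carbon between the two oxygens and the silyloxymethyl carbon para to it. It is secured by the polarisation of the ynol ether, whose β-carbon attacks the ketene carbonyl, and by the substituent sitting on C3 of the cyclobutenone.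

**Step 11**
Reactants: 21 resorcinol monosilyl ether
Product: 22 2-{(1S,2R)-2-[3,4-bis(benzyloxy)phenyl]-1-[3,5-bis(benzyloxy)phenyl]-2-hydroxyethyl}-5-(hydroxymethyl)benzene-1,3-diol
Conditions: Bu4NF, THF, 0 °C → rt
Reagents that add atoms: none
Why: Fluoride-mediated desilylation cleaves the aryl triisopropylsilyl ether and both tert-butyldimethylsilyl ethers in one operation and makes the two phenols of ring A equivalent.

**Step 12**
Reactants: 22 resorcinol diol
Product: 23 (2S,3S)-2-[3,4-bis(benzyloxy)phenyl]-3-[3,5-bis(benzyloxy)phenyl]-6-(hydroxymethyl)-2,3-dihydro-1-benzofuran-4-ol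
Conditions: p-TsOH·H2O (10 mol %), CH2Cl2, 0 °C → rt
Reagents that add atoms: none
Why: Acid-catalysed cyclodehydration, in which the p-benzyloxybenzylic alcohol ionises and either equivalent phenol closes the five-membered ring on the cation anti to the C3 aryl group; the 2,3-trans ring is the kinetic product and, through reversible C2–O ionisation, also the thermodynamic one, so C3 dictates C2.

**Step 13**
Reactants: 23 benzylic alcohol
Product: 24 (2S,3S)-2-[3,4-bis(benzyloxy)phenyl]-3-[3,5-bis(benzyloxy)phenyl]-4-hydroxy-2,3-dihydro-1-benzofuran-6-carbaldehyde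
Conditions: MnO2, EtOAc, rt
Reagents that add atoms: none
Why: MnO2 oxidises benzylic alcohols selectively to aldehydes and leaves the phenol, the benzyl ethers and the dihydrofuran C–H bonds alone.

**Step 14**
Reactants: 25 4-(benzyloxy)-3-methoxybenzyl alcohol
Product: 26 diethyl [4-(benzyloxy)-3-methoxybenzyl]phosphonate
Conditions: P(OEt)3, ZnI2, PhMe, reflux
Reagents that add atoms: triethyl phosphite, CCOP(OCC)OCC
Why: ZnI2-mediated one-flask conversion of an electron-rich benzylic alcohol into its diethyl phosphonate with triethyl phosphite (an Arbuzov-type process).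

**Step 15**
Reactants: 24 aldehyde; 26 benzylphosphonate
Product: 27 (2S,3S)-6-{(E)-2-[4-(benzyloxy)-3-methoxyphenyl]ethenyl}-2-[3,4-bis(benzyloxy)phenyl]-3-[3,5-bis(benzyloxy)phenyl]-2,3-dihydro-1-benzofuran-4-ol
Conditions: KOt-Bu (excess), THF, 0 °C → rt
Reagents that add atoms: none
Why: Horner–Wadsworth–Emmons olefination of a semi-stabilised benzylphosphonate anion with an aromatic aldehyde should give the E-stilbene; one extra equivalent of base is spent on the C4 phenol, whose phenoxide is meta to the formyl group and does not deactivate it.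

**Step 16**
Reactants: 27 penta-benzyl ether
Product: 28 (2S,3S)-2-(3,4-dihydroxyphenyl)-3-(3,5-dihydroxyphenyl)-6-[(E)-2-(4-hydroxy-3-methoxyphenyl)ethenyl]-2,3-dihydro-1-benzofuran-4-ol (CNP0199755.1)
Conditions: BCl3, C6HMe5, CH2Cl2, −78 °C; then MeOH
Reagents that add atoms: none
Why: Lewis acid debenzylation with BCl3 and pentamethylbenzene as a non-basic benzyl-cation scavenger cleaves aryl benzyl ethers at −78 °C without hydrogen, so the stilbene alkene, the methyl ether and the dihydrofuran should survive.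

**Compound list**
1 | 3,5-bis(benzyloxy)phenylacetic acid | OC(=O)Cc1cc(OCc2ccccc2)cc(OCc2ccccc2)c1 | starting material
2 | (4R)-4-benzyl-1,3-oxazolidin-2-one | O=C1N[C@H](Cc2ccccc2)CO1 | starting material
3 | [3,5-bis(benzyloxy)phenyl]acetic pivalic anhydride | CC(C)(C)C(=O)OC(=O)Cc1cc(OCc2ccccc2)cc(OCc2ccccc2)c1 | intermediate
4 | (4R)-4-benzyl-3-{[3,5-bis(benzyloxy)phenyl]acetyl}-1,3-oxazolidin-2-one | O=C(Cc1cc(OCc2ccccc2)cc(OCc2ccccc2)c1)N1[C@H](Cc2ccccc2)COC1=O | intermediate
5 | 3,4-bis(benzyloxy)benzaldehyde | O=Cc1ccc(OCc2ccccc2)c(OCc2ccccc2)c1 | starting material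
6 | dibutylboron Z-enolate of 4 | CCCCB(CCCC)O/C(=C\c1cc(OCc2ccccc2)cc(OCc2ccccc2)c1)N1[C@H](Cc2ccccc2)COC1=O | intermediate
7 | (4R)-4-benzyl-3-{(2R,3R)-3-[3,4-bis(benzyloxy)phenyl]-2-[3,5-bis(benzyloxy)phenyl]-3-hydroxypropanoyl}-1,3-oxazolidin-2-one | O=C(N1[C@H](Cc2ccccc2)COC1=O)[C@H](c1cc(OCc2ccccc2)cc(OCc2ccccc2)c1)[C@@H](O)c1ccc(OCc2ccccc2)c(OCc2ccccc2)c1 | intermediate
8 | (4R)-4-benzyl-3-{(2R,3R)-3-[3,4-bis(benzyloxy)phenyl]-2-[3,5-bis(benzyloxy)phenyl]-3-(tert-butyldimethylsilyloxy)propanoyl}-1,3-oxazolidin-2-one | O=C(N1[C@H](Cc2ccccc2)COC1=O)[C@H](c1cc(OCc2ccccc2)cc(OCc2ccccc2)c1)[C@@H](O[Si](C)(C)C(C)(C)C)c1ccc(OCc2ccccc2)c(OCc2ccccc2)c1 | intermediate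
9 | (2S,3R)-3-[3,4-bis(benzyloxy)phenyl]-2-[3,5-bis(benzyloxy)phenyl]-3-(tert-butyldimethylsilyloxy)propan-1-ol | OC[C@H](c1cc(OCc2ccccc2)cc(OCc2ccccc2)c1)[C@@H](O[Si](C)(C)C(C)(C)C)c1ccc(OCc2ccccc2)c(OCc2ccccc2)c1 | intermediate
10 | (2R,3R)-3-[3,4-bis(benzyloxy)phenyl]-2-[3,5-bis(benzyloxy)phenyl]-3-(tert-butyldimethylsilyloxy)propanal | O=C[C@H](c1cc(OCc2ccccc2)cc(OCc2ccccc2)c1)[C@@H](O[Si](C)(C)C(C)(C)C)c1ccc(OCc2ccccc2)c(OCc2ccccc2)c1 | intermediate
11 | (3R,4R)-4-[3,4-bis(benzyloxy)phenyl]-3-[3,5-bis(benzyloxy)phenyl]-1,1-dibromo-4-(tert-butyldimethylsilyloxy)but-1-ene | BrC(Br)=C[C@H](c1cc(OCc2ccccc2)cc(OCc2ccccc2)c1)[C@@H](O[Si](C)(C)C(C)(C)C)c1ccc(OCc2ccccc2)c(OCc2ccccc2)c1 | intermediate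
12 | lithium (3S,4R)-4-[3,4-bis(benzyloxy)phenyl]-3-[3,5-bis(benzyloxy)phenyl]-4-(tert-butyldimethylsilyloxy)but-1-yn-1-ide | [Li]C#C[C@H](c1cc(OCc2ccccc2)cc(OCc2ccccc2)c1)[C@@H](O[Si](C)(C)C(C)(C)C)c1ccc(OCc2ccccc2)c(OCc2ccccc2)c1 | intermediate
13 | lithium (3S,4R)-4-[3,4-bis(benzyloxy)phenyl]-3-[3,5-bis(benzyloxy)phenyl]-4-(tert-butyldimethylsilyloxy)but-1-yn-1-olate | [Li]OC#C[C@H](c1cc(OCc2ccccc2)cc(OCc2ccccc2)c1)[C@@H](O[Si](C)(C)C(C)(C)C)c1ccc(OCc2ccccc2)c(OCc2ccccc2)c1 | intermediate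
14 | (3S,4R)-4-[3,4-bis(benzyloxy)phenyl]-3-[3,5-bis(benzyloxy)phenyl]-4-(tert-butyldimethylsilyloxy)-1-(triisopropylsilyloxy)but-1-yne | CC(C)[Si](C(C)C)(C(C)C)OC#C[C@H](c1cc(OCc2ccccc2)cc(OCc2ccccc2)c1)[C@@H](O[Si](C)(C)C(C)(C)C)c1ccc(OCc2ccccc2)c(OCc2ccccc2)c1 | intermediate
15 | tert-butyldimethyl(prop-2-yn-1-yloxy)silane | C#CCO[Si](C)(C)C(C)(C)C | starting material
16 | 3-[(tert-butyldimethylsilyloxy)methyl]-4,4-dichlorocyclobut-2-en-1-one | O=C1C=C(CO[Si](C)(C)C(C)(C)C)C1(Cl)Cl | intermediate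
17 | 3-[(tert-butyldimethylsilyloxy)methyl]cyclobut-2-en-1-one | O=C1C=C(CO[Si](C)(C)C(C)(C)C)C1 | intermediate
18 | 3-[(tert-butyldimethylsilyloxy)methyl]buta-1,3-dien-1-one | O=C=CC(=C)CO[Si](C)(C)C(C)(C)C | intermediate
19 | 2-{(1S,2R)-2-[3,4-bis(benzyloxy)phenyl]-1-[3,5-bis(benzyloxy)phenyl]-2-(tert-butyldimethylsilyloxy)ethyl}-4-[3-(tert-butyldimethylsilyloxy)prop-1-en-2-yl]-3-(triisopropylsilyloxy)cyclobut-2-en-1-one (C4 epimers) | O=C1C([C@H](c2cc(OCc3ccccc3)cc(OCc3ccccc3)c2)[C@@H](O[Si](C)(C)C(C)(C)C)c2ccc(OCc3ccccc3)c(OCc3ccccc3)c2)=C(O[Si](C(C)C)(C(C)C)C(C)C)C1C(=C)CO[Si](C)(C)C(C)(C)C | intermediate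
20 | (3E)-2-{(1S,2R)-2-[3,4-bis(benzyloxy)phenyl]-1-[3,5-bis(benzyloxy)phenyl]-2-(tert-butyldimethylsilyloxy)ethyl}-5-[(tert-butyldimethylsilyloxy)methyl]-3-(triisopropylsilyloxy)hexa-1,3,5-trien-1-one | O=C=C([C@H](c1cc(OCc2ccccc2)cc(OCc2ccccc2)c1)[C@@H](O[Si](C)(C)C(C)(C)C)c1ccc(OCc2ccccc2)c(OCc2ccccc2)c1)/C(O[Si](C(C)C)(C(C)C)C(C)C)=C\C(=C)CO[Si](C)(C)C(C)(C)C | intermediate
21 | 2-{(1S,2R)-2-[3,4-bis(benzyloxy)phenyl]-1-[3,5-bis(benzyloxy)phenyl]-2-(tert-butyldimethylsilyloxy)ethyl}-5-[(tert-butyldimethylsilyloxy)methyl]-3-(triisopropylsilyloxy)phenol | Oc1cc(CO[Si](C)(C)C(C)(C)C)cc(O[Si](C(C)C)(C(C)C)C(C)C)c1[C@H](c1cc(OCc2ccccc2)cc(OCc2ccccc2)c1)[C@@H](O[Si](C)(C)C(C)(C)C)c1ccc(OCc2ccccc2)c(OCc2ccccc2)c1 | intermediate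
22 | 2-{(1S,2R)-2-[3,4-bis(benzyloxy)phenyl]-1-[3,5-bis(benzyloxy)phenyl]-2-hydroxyethyl}-5-(hydroxymethyl)benzene-1,3-diol | Oc1cc(CO)cc(O)c1[C@H](c1cc(OCc2ccccc2)cc(OCc2ccccc2)c1)[C@@H](O)c1ccc(OCc2ccccc2)c(OCc2ccccc2)c1 | intermediate
23 | (2S,3S)-2-[3,4-bis(benzyloxy)phenyl]-3-[3,5-bis(benzyloxy)phenyl]-6-(hydroxymethyl)-2,3-dihydro-1-benzofuran-4-ol | OCc1cc(O)c2c(c1)O[C@H](c1ccc(OCc3ccccc3)c(OCc3ccccc3)c1)[C@H]2c1cc(OCc2ccccc2)cc(OCc2ccccc2)c1 | intermediate
24 | (2S,3S)-2-[3,4-bis(benzyloxy)phenyl]-3-[3,5-bis(benzyloxy)phenyl]-4-hydroxy-2,3-dihydro-1-benzofuran-6-carbaldehyde | O=Cc1cc(O)c2c(c1)O[C@H](c1ccc(OCc3ccccc3)c(OCc3ccccc3)c1)[C@H]2c1cc(OCc2ccccc2)cc(OCc2ccccc2)c1 | intermediate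
25 | 4-(benzyloxy)-3-methoxybenzyl alcohol | COc1cc(CO)ccc1OCc1ccccc1 | starting material
26 | diethyl [4-(benzyloxy)-3-methoxybenzyl]phosphonate | CCOP(=O)(Cc1ccc(OCc2ccccc2)c(OC)c1)OCC | intermediate
27 | (2S,3S)-6-{(E)-2-[4-(benzyloxy)-3-methoxyphenyl]ethenyl}-2-[3,4-bis(benzyloxy)phenyl]-3-[3,5-bis(benzyloxy)phenyl]-2,3-dihydro-1-benzofuran-4-ol | COc1cc(/C=C/c2cc(O)c3c(c2)O[C@H](c2ccc(OCc4ccccc4)c(OCc4ccccc4)c2)[C@H]3c2cc(OCc3ccccc3)cc(OCc3ccccc3)c2)ccc1OCc1ccccc1 | intermediate
28 | (2S,3S)-2-(3,4-dihydroxyphenyl)-3-(3,5-dihydroxyphenyl)-6-[(E)-2-(4-hydroxy-3-methoxyphenyl)ethenyl]-2,3-dihydro-1-benzofuran-4-ol | COc1cc(/C=C/c2cc(O)c3c(c2)O[C@H](c2ccc(O)c(O)c2)[C@H]3c2cc(O)cc(O)c2)ccc1O | target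

**Totals**
Total step count: 16. Longest linear sequence: 13 steps (steps 1–7, 10–13, 15, 16); steps 8–9 and step 14 are side branches.

**Steps most likely to fail**

Step 10. The vinylketene may be consumed by self-condensation, or by acylating the newly formed phenol, faster than the hindered α-branched ynol ether captures it. Prolonged heating may also shift silicon from oxygen to carbon in the ynol ether. The fallback sets out from 14 and generates the same vinylketene at room temperature by photochemical Wolff rearrangement instead of thermal ring opening. Methyl vinyl ketone and aqueous formaldehyde with DABCO (Baylis–Hillman reaction) should give 3-(hydroxymethyl)but-3-en-2-one F1. TBSCl and imidazole convert it into 3-[(tert-butyldimethylsilyloxy)methyl]but-3-en-2-one F2. LiN(SiMe3)2 and 2,2,2-trifluoroethyl trifluoroacetate give the diketone 5-[(tert-butyldimethylsilyloxy)methyl]-1,1,1-trifluorohex-5-ene-2,4-dione F3, which is treated without isolation with methanesulfonyl azide and Et3N to give 3-[(tert-butyldimethylsilyloxy)methyl]-1-diazobut-3-en-2-one F4. Irradiation of F4 with 14 (300 nm, ClCH2CH2Cl, rt, then brief warming to 80 °C) enters the cascade at 18 and comes back to the route at 21.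

Step 7. Oxygen transfer to the hindered acetylide may stall, and in the strongly basic medium proton transfer from the propargylic, benzylic C3–H could erode the stereocentre or start β-elimination of the silyloxy group. The fallback sets out from 11 and oxygenates the alkyne terminus through a hypervalent iodine intermediate instead of oxidising the acetylide. Quenching the n-BuLi reaction of 11 with NH4Cl gives the terminal alkyne (3R,4R)-4-[3,4-bis(benzyloxy)phenyl]-3-[3,5-bis(benzyloxy)phenyl]-4-(tert-butyldimethylsilyloxy)but-1-yne F5. PhI(OH)OTs converts it into the alkynyl(phenyl)iodonium tosylate F6, and catalytic CuOTf collapses this to the alkynyl tosylate F7. MeLi at −78 °C attacks sulfur and releases ynolate 13 within minutes, and TIPSOTf then gives 14, where the route is rejoined.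

Step 8. The inductively deactivated propargylic ether may add dichloroketene slowly, and the ZnCl2 formed may cleave the silyl ether or polymerise the ketene first. The fallback sets out from 15 and uses a keteniminium [2+2] cycloaddition, which needs no zinc and no dechlorination. N,N-Dimethylacetamide, Tf2O and 2,4,6-collidine give N,N-dimethylketeniminium triflate F8, which adds to 15 to give 3-[(tert-butyldimethylsilyloxy)methyl]-N,N-dimethylcyclobut-2-en-1-iminium triflate F9. Aqueous NaHCO3 hydrolysis gives 17 directly, where the route is rejoined, so that 16 and step 9 are bypassed.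

**Further compounds**
F1 | step 10 | 3-(hydroxymethyl)but-3-en-2-one | CC(=O)C(=C)CO
F2 | step 10 | 3-[(tert-butyldimethylsilyloxy)methyl]but-3-en-2-one | CC(=O)C(=C)CO[Si](C)(C)C(C)(C)C
F3 | step 10 | 5-[(tert-butyldimethylsilyloxy)methyl]-1,1,1-trifluorohex-5-ene-2,4-dione | FC(F)(F)C(=O)CC(=O)C(=C)CO[Si](C)(C)C(C)(C)C
F4 | step 10 | 3-[(tert-butyldimethylsilyloxy)methyl]-1-diazobut-3-en-2-one | [N-]=[N+]=CC(=O)C(=C)CO[Si](C)(C)C(C)(C)C
F5 | step 7 | (3R,4R)-4-[3,4-bis(benzyloxy)phenyl]-3-[3,5-bis(benzyloxy)phenyl]-4-(tert-butyldimethylsilyloxy)but-1-yne | C#C[C@H](c1cc(OCc2ccccc2)cc(OCc2ccccc2)c1)[C@@H](O[Si](C)(C)C(C)(C)C)c1ccc(OCc2ccccc2)c(OCc2ccccc2)c1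
F6 | step 7 | [(3S,4R)-4-[3,4-bis(benzyloxy)phenyl]-3-[3,5-bis(benzyloxy)phenyl]-4-(tert-butyldimethylsilyloxy)but-1-yn-1-yl](phenyl)iodonium 4-methylbenzenesulfonate | Cc1ccc(S(=O)(=O)[O-])cc1.c1ccc([I+]C#C[C@H](c2cc(OCc3ccccc3)cc(OCc3ccccc3)c2)[C@@H](O[Si](C)(C)C(C)(C)C)c2ccc(OCc3ccccc3)c(OCc3ccccc3)c2)cc1
F7 | step 7 | (3S,4R)-4-[3,4-bis(benzyloxy)phenyl]-3-[3,5-bis(benzyloxy)phenyl]-4-(tert-butyldimethylsilyloxy)but-1-yn-1-yl 4-methylbenzenesulfonate | Cc1ccc(S(=O)(=O)OC#C[C@H](c2cc(OCc3ccccc3)cc(OCc3ccccc3)c2)[C@@H](O[Si](C)(C)C(C)(C)C)c2ccc(OCc3ccccc3)c(OCc3ccccc3)c2)cc1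
F8 | step 8 | N,N-dimethylketeniminium triflate | C=C=[N+](C)C.[O-]S(=O)(=O)C(F)(F)F
F9 | step 8 | 3-[(tert-butyldimethylsilyloxy)methyl]-N,N-dimethylcyclobut-2-en-1-iminium triflate | C[N+](C)=C1C=C(CO[Si](C)(C)C(C)(C)C)C1.[O-]S(=O)(=O)C(F)(F)F
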